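The numbering used is: C7/C7' are the ArCH–O carbons, C8 the CH bridgehead, C8' the C(OH) bridgehead, C9/C9' the OCH2 carbons; ring A is C7–O–C9'–C8'–C8 and ring B is C7'–O–C9–C8–C8'. The route rests on C7 and C7' carrying the same guaiacyl group on either side of the core C9–C8–C8'–C9', so the skeleton is C2-symmetric once C8 and C8' are sp2.
Target ⇐ desilylation and syn addition of H (to C8) and OH (to C8') on the face opposite both aryls ⇐ bicyclic ene with C8=C8' at the fusion of rings A and B, whose two alkene carbons are equivalent.
Bicyclic ene ⇐ ring B by O–C9 displacement of an allylic bromide ⇐ ring A by 1,4-bromoetherification (O–C9' bond) of a 1,4-diaryl-2,3-dimethylenebutane-1,4-diol; ring A is closed first, ring B second.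
Dienediol ⇐ C7–C8 and C7'–C8' bonds made in one flask from two molecules of O-silylated vanillin and a but-2-yne-1,4-diyl bis(pinacol boronate) under a chiral phosphoric acid; bis(boronate) ⇐ acetylene bis-Grignard and two molecules of (iodomethyl)boronate.

Key step: step 3

Assumption: the (R)-phosphoric acid is taken to open the Re face of an aryl aldehyde to the boronate, as in allylboration with allyl pinacol boronate; should the sense be reversed here, the enantiomeric acid is used and nothing else changes.

Step 1
Reactants: 1 vanillin
Product: 2 3-methoxy-4-[(triisopropylsilyl)oxy]benzaldehyde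
Conditions: TIPSCl (1.1 equiv), imidazole (2 equiv), DMF, 0 °C to rt
Reagents that add atoms: chlorotriisopropylsilane, CC(C)[Si](Cl)(C(C)C)C(C)C
Why: O-silylation of the phenol with a silyl chloride and imidazole; the triisopropylsilyl ether is chosen because it should survive NaH in step 5 and alkaline peroxide in step 6 better than a tert-butyldimethylsilyl ether and still falls to fluoride in step 7.

Step 2
Reactants: 3 ethynylmagnesium bromide; 4 2-(iodomethyl)-4,4,5,5-tetramethyl-1,3,2-dioxaborolane (2.2 equiv)
Product: 6 2,2'-(but-2-yne-1,4-diyl)bis(4,4,5,5-tetramethyl-1,3,2-dioxaborolane), via ethyne-1,2-diylbis(magnesium bromide) 5 (not isolated)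
Conditions: EtMgBr (1.0 equiv), THF, 40 °C; then 4, −30 °C to rt; rapid cold aqueous NH4Cl work-up, pentane
Reagents that add atoms: none
Why: EtMgBr removes the second acetylenic proton, each C–Mg end then adds to the boron of 4 and the alkynyl group shifts from boron to the CH2 carbon with loss of iodide (Matteson-type homologation, the standard way from metal acetylides to propargylic boronates), and the product is kept cold and base-free so that it does not isomerise to the allenyl boronate.

Step 3
Reactants: 2 3-methoxy-4-[(triisopropylsilyl)oxy]benzaldehyde (2.1 equiv); 6 2,2'-(but-2-yne-1,4-diyl)bis(4,4,5,5-tetramethyl-1,3,2-dioxaborolane)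
Product: 9 (1S,4S)-1,4-bis{3-methoxy-4-[(triisopropylsilyl)oxy]phenyl}-2,3-dimethylidenebutane-1,4-diol, via allenyl carbinol borate 7 (not isolated), via dienediol bis(borate) 8 (not isolated)
Conditions: (R)-3,3'-bis(2,4,6-triisopropylphenyl)-1,1'-binaphthalene-2,2'-diyl hydrogen phosphate (10 mol %), 4 Å MS, toluene, −30 °C to 0 °C; then aq. NaHCO3, rt
Reagents that add atoms: none
Why: Proposed new method: the phosphoric acid binds a pinacol oxygen of 6 through its O–H and the formyl C–H of 2 through its P=O, and in this closed six-membered SE2' transition state the propargylic C–B bond adds at the remote alkyne carbon (C7–C8 bond) to give allenyl carbinol borate 7, whose remaining CH2–B group is now an allylic boronate and adds a second molecule of 2 through a chair-like SE2' transition state at the central allene carbon (C7'–C8' bond), which leaves the 2,3-dimethylene unit of 8. The closest known reactions are the chiral-phosphoric-acid-catalysed allylboration and allenylboronate propargylation of aldehydes, the addition of propargylic pinacol boronates to aldehydes to give allenyl carbinols, the allylboration with buta-2,3-dienyl boronates to give dien-2-yl carbinols and the racemic double addition of 1,4-dimetallated but-2-ynes to two carbonyl groups; new is the combination of both additions under one chiral catalyst. No ring is closed here, since rings A and B are formed in steps 4 and 5. Both new stereocentres, C7 and C7', are set by the catalyst, which should expose the Re face of each aldehyde and so give the S configuration at each carbinol carbon. The step needs the like (S,S) diol in preference to the meso diol and needs complete double addition: since one catalyst controls both additions in the same sense, most of the minor enantiomer of the first addition should end in the meso diol, which is removed by chromatography, and allylic boronate 7 is more reactive than propargylic boronate 6, so that the mono-adduct should not build up.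

Step 4
Reactants: 9 (1S,4S)-1,4-bis{3-methoxy-4-[(triisopropylsilyl)oxy]phenyl}-2,3-dimethylidenebutane-1,4-diol
Product: 10 (S)-{(5S)-4-(bromomethyl)-5-{3-methoxy-4-[(triisopropylsilyl)oxy]phenyl}-2,5-dihydrofuran-3-yl}{3-methoxy-4-[(triisopropylsilyl)oxy]phenyl}methanol
Conditions: NBS (1.05 equiv), NaHCO3, CH2Cl2, −78 °C to −40 °C, dark
Reagents that add atoms: N-bromosuccinimide, O=C1CCC(=O)N1Br
Why: Electrophilic bromine adds to the terminal carbon C9 of the diene and the allyl cation over C8–C8'–C9' is captured at its far end C9' by the hydroxyl oxygen on C7, the only closure that gives a five-membered ring (1,4-bromoetherification of a conjugated diene, a halocyclisation), so ring A closes with C8=C8' inside it; the C2 symmetry of 9 makes the two ways of starting identical, and C7 and C7' are not touched.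

Step 5
Reactants: 10 (S)-{(5S)-4-(bromomethyl)-5-{3-methoxy-4-[(triisopropylsilyl)oxy]phenyl}-2,5-dihydrofuran-3-yl}{3-methoxy-4-[(triisopropylsilyl)oxy]phenyl}methanol
Product: 11 (1S,4S)-1,4-bis{3-methoxy-4-[(triisopropylsilyl)oxy]phenyl}-1,3,4,6-tetrahydrofuro[3,4-c]furan (double bond C8=C8' at the ring fusion, both aryls on the same face)
Conditions: NaH (1.3 equiv), THF, 0 °C to rt
Reagents that add atoms: none
Why: Intramolecular Williamson etherification in which the alkoxide on C7' displaces the primary allylic bromide at C9 (5-exo-tet, the two groups being held cis on the ring A double bond) and closes ring B; no stereocentre is involved and the C2 axis reappears.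

Step 6
Reactants: 11 (1S,4S)-1,4-bis{3-methoxy-4-[(triisopropylsilyl)oxy]phenyl}-1,3,4,6-tetrahydrofuro[3,4-c]furan
Product: 13 (1R,3aS,4S,6aR)-1,4-bis{3-methoxy-4-[(triisopropylsilyl)oxy]phenyl}tetrahydro-1H,3H-furo[3,4-c]furan-3a(4H)-ol, via tertiary alkylborane 12 (not isolated)
Conditions: BH3·THF (3 equiv), THF, 0 °C to rt; then 3 M NaOH, 30% H2O2, 0 °C
Reagents that add atoms: hydrogen peroxide, OO; borane (as its THF complex), B (its boron stays only in 12)
Why: Hydroboration–oxidation in which borane adds H and B syn across C8=C8' from the face that carries only the hydrogens of C7 and C7', away from both aryl groups, and the C–B bond is oxidised with retention, which sets C8 (H) and C8' (OH) cis to each other and trans to the aryls; the two alkene carbons are exchanged by the C2 axis, so there is no regiochemical question, and the ring should hold back β-alkoxy elimination as in the hydroboration of 2,5-dihydrofuran.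

Step 7
Reactants: 13 (1R,3aS,4S,6aR)-1,4-bis{3-methoxy-4-[(triisopropylsilyl)oxy]phenyl}tetrahydro-1H,3H-furo[3,4-c]furan-3a(4H)-ol
Product: 14 (1R,3aS,4S,6aR)-1,4-bis(4-hydroxy-3-methoxyphenyl)tetrahydro-1H,3H-furo[3,4-c]furan-3a(4H)-ol (the target)
Conditions: TBAF (2.4 equiv), AcOH (2.4 equiv), THF, 0 °C
Reagents that add atoms: none
Why: Fluoride cleavage of the two aryl silyl ethers, with acetic acid keeping the liberated phenoxides protonated so that the p-hydroxybenzylic ether carbons C7 and C7' are not opened to quinone methides and keep their configuration.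

Compound list
1 | vanillin | COc1cc(C=O)ccc1O | starting material
2 | 3-methoxy-4-[(triisopropylsilyl)oxy]benzaldehyde | COc1cc(C=O)ccc1O[Si](C(C)C)(C(C)C)C(C)C | intermediate
3 | ethynylmagnesium bromide | C#C[Mg]Br | starting material
4 | 2-(iodomethyl)-4,4,5,5-tetramethyl-1,3,2-dioxaborolane | CC1(C)OB(CI)OC1(C)C | starting material
5 | ethyne-1,2-diylbis(magnesium bromide) | Br[Mg]C#C[Mg]Br | intermediate (not isolated)
6 | 2,2'-(but-2-yne-1,4-diyl)bis(4,4,5,5-tetramethyl-1,3,2-dioxaborolane) | CC1(C)OB(CC#CCB2OC(C)(C)C(C)(C)O2)OC1(C)C | intermediate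
7 | (S)-allenyl carbinol borate: O-pinacolboryl ether of 1-aryl-2-[(pinacolboryl)methyl]buta-2,3-dien-1-ol | C=C=C(CB1OC(C)(C)C(C)(C)O1)[C@@H](OB1OC(C)(C)C(C)(C)O1)c1ccc(O[Si](C(C)C)(C(C)C)C(C)C)c(OC)c1 | intermediate (not isolated)
8 | bis(O-pinacolboryl) ether of the (1S,4S)-dienediol | CC1(C)OB(O[C@@H](c2ccc(O[Si](C(C)C)(C(C)C)C(C)C)c(OC)c2)C(=C)C(=C)[C@@H](OB2OC(C)(C)C(C)(C)O2)c2ccc(O[Si](C(C)C)(C(C)C)C(C)C)c(OC)c2)OC1(C)C | intermediate (not isolated)
9 | (1S,4S)-1,4-bis{3-methoxy-4-[(triisopropylsilyl)oxy]phenyl}-2,3-dimethylidenebutane-1,4-diol | O[C@@H](c1ccc(O[Si](C(C)C)(C(C)C)C(C)C)c(OC)c1)C(=C)C(=C)[C@@H](O)c1ccc(O[Si](C(C)C)(C(C)C)C(C)C)c(OC)c1 | intermediate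
10 | (S)-{(5S)-4-(bromomethyl)-5-aryl-2,5-dihydrofuran-3-yl}(aryl)methanol, aryl = 3-methoxy-4-[(triisopropylsilyl)oxy]phenyl | O[C@@H](c1ccc(O[Si](C(C)C)(C(C)C)C(C)C)c(OC)c1)C1=C(CBr)[C@H](c2ccc(O[Si](C(C)C)(C(C)C)C(C)C)c(OC)c2)OC1 | intermediate
11 | (1S,4S)-1,4-bis{3-methoxy-4-[(triisopropylsilyl)oxy]phenyl}-1,3,4,6-tetrahydrofuro[3,4-c]furan | COc1cc([C@@H]2OCC3=C2CO[C@H]3c2ccc(O[Si](C(C)C)(C(C)C)C(C)C)c(OC)c2)ccc1O[Si](C(C)C)(C(C)C)C(C)C | intermediate
12 | tertiary alkylborane: BH2 on C8' and H on C8, both on the face opposite the aryls | COc1cc([C@@H]2OC[C@@]3(B)[C@@H]2CO[C@H]3c2ccc(O[Si](C(C)C)(C(C)C)C(C)C)c(OC)c2)ccc1O[Si](C(C)C)(C(C)C)C(C)C | intermediate (not isolated)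
13 | (1R,3aS,4S,6aR)-1,4-bis{3-methoxy-4-[(triisopropylsilyl)oxy]phenyl}tetrahydro-1H,3H-furo[3,4-c]furan-3a(4H)-ol | COc1cc([C@@H]2OC[C@@]3(O)[C@@H]2CO[C@H]3c2ccc(O[Si](C(C)C)(C(C)C)C(C)C)c(OC)c2)ccc1O[Si](C(C)C)(C(C)C)C(C)C | intermediate
14 | (1R,3aS,4S,6aR)-1,4-bis(4-hydroxy-3-methoxyphenyl)tetrahydro-1H,3H-furo[3,4-c]furan-3a(4H)-ol | COc1cc([C@@H]2OC[C@@]3(O)[C@@H]2CO[C@H]3c2ccc(O)c(OC)c2)ccc1O | target

Total step count: 7. Longest linear sequence: 6 steps (steps 1, 3, 4, 5, 6, 7 from vanillin; the boronate branch, steps 2 to 7, is equally long).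

Steps most likely to fail

Step 3 (proposed new method). The acid may fail to control the aldehyde face in one of the two additions, since the propargylic and the allylic boronate need not respond alike. Acid-promoted protodeboronation or stalling after the first addition are the other risks.

Step 4. Capture of the allyl cation at C9' by the hydroxyl group may be too slow. A 1,2-shift of the β-hydroxy cation (semipinacol pathway) or bromination of the electron-rich aryl rings would then take over. The fallback sets out from 9 and returns at 11, bypassing 10. Bromine (1.0 equiv, CH2Cl2, −78 °C, solid NaHCO3) is added 1,4 across the 2,3-disubstituted diene, with bromide as an external and faster nucleophile for C9'. This should give the (1S,4S,2E)-2,3-bis(bromomethyl)but-2-ene-1,4-diol F1, in which the two bromomethyl groups are trans, so each lies cis to the carbinol on the other alkene carbon. NaH in THF then closes rings A and B by two Williamson displacements to give 11. Any bromoether 10 formed alongside converges on 11 under the same base.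

Step 6. Hydroboration of the tetrasubstituted alkene, deactivated by four allylic C–O bonds, may be sluggish, or the tertiary alkylborane may undergo β-alkoxy elimination with ring opening before it is oxidised. The fallback sets out from 11 and returns at 13. It is a Mukaiyama-type hydration by hydrogen-atom transfer: Mn(dpm)3 (dpm = 2,2,6,6-tetramethylheptane-3,5-dionate, catalytic), PhSiH3, O2, iPrOH–CH2Cl2, 0 °C. The hydrogen atom should be delivered to C8 from the face opposite the aryls. The tertiary radical at C8' can take up O2 only on the same face, because the ring fusion must be cis. This gives the tertiary hydroperoxide F2, which is reduced in the same flask with PPh3 to 13.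

Further compounds
F1 | step 4 | (1S,4S,2E)-2,3-bis(bromomethyl)-1,4-bis{3-methoxy-4-[(triisopropylsilyl)oxy]phenyl}but-2-ene-1,4-diol | O[C@@H](c1ccc(O[Si](C(C)C)(C(C)C)C(C)C)c(OC)c1)/C(CBr)=C(CBr)/[C@@H](O)c1ccc(O[Si](C(C)C)(C(C)C)C(C)C)c(OC)c1
F2 | step 6 | 3a-hydroperoxide corresponding to 13 (OOH on C8', H on C8, both opposite the aryls) | COc1cc([C@@H]2OC[C@@]3(OO)[C@@H]2CO[C@H]3c2ccc(O[Si](C(C)C)(C(C)C)C(C)C)c(OC)c2)ccc1O[Si](C(C)C)(C(C)C)C(C)C
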